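D, the limiting reagent, is the account here: each percent charged must stand in cD, in L, in J or in a gap.

| setting | birch | alder | zeta | alpha |
|---|---|---|---|---|
| D | 1 M | 1 M | 1.0 M | 1.0 M |
| G | 1 M | 1 M | 1.00 M | 1.00 M |
| Z | 1.4 M | 2.2 M | 1.00 M | 1.00 M |
| remark | run made earlier | run made earlier |  |  |
| time |  |  | 4.0 min | 10 min |

| run | time / min | D / % | J / % | L / % |
|---|---|---|---|---|
| birch | 0.333 | 86 | 1 | 8 |
| birch | 0.500 | 79 | 4 | 11 |
| birch | 0.667 | 79 | 6 | 15 |
| birch | 1.00 | 64 | 7 | 23 |
| birch | 1.50 | 56 | 9 | 25 |
| birch | 2.50 | 42 | 12 | 32 |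
| birch | 4.00 | 32 | 15 | 39 |
| alder | 0.200 | 86 | 3 | 5 |
| alder | 0.667 | 71 | 7 | 18 |
| alder | 1.00 | 61 | 8 | 18 |
| alder | 1.50 | 52 | 9 | 25 |
| alder | 2.50 | 38 | 14 | 35 |
| alder | 3.00 | 33 | 13 | 35 |
| alder | 4.00 | 25 | 13 | 42 |

(readings scatter by 1.5 percentage points)
1. which of these there is most of at the end, counted by the D in it, zeta (D / L / J)
2. which of these there is most of at the end, counted by the D in it, alpha (D / L / J)
3. amount of the one of these that there is most of at the end, in percent of the D charged, zeta
4. amount of the one of these that there is most of at the end, in percent of the D charged, alpha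
- what was read earlier has a scatter of 1.5 percentage points, one standard deviation

1. Birch closes at 4.00 min with a gap of 14.0 %, alder with 20.0 %. From birch to alder the gap grows 1.43-fold and the charge of Z 1.57-fold, so the gap is booked as a leak of D into Z, pseudo-first-order in cD with cZ held at its charge.

2. The leak needs the mean of cD, not its curve. The loss of D reads as second-order, so the mean fraction left is the end fraction times the ln of its reciprocal, over the fraction lost. For birch this gives 53.6 %; the birch readings, summed by trapezoids, give 54.1 %.

3. Birch and alder together give 0.0479 /M/min: the leak constant κ, the fraction of D lost to the gap per M of Z, per minute and per unit of mean fraction left.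

4. This reckoning draws the second-order constant linearly in cZ, which gives 0.422 /min for zeta and alpha. Zeta then keeps 37.2 % of its D and books 11.2 % to the gap. The rest splits as in the last readings, 74.3 % to L, so L closes at 38.3 %. Alpha keeps 19.2 %, books 18.8 % to the gap and closes L at 46.1 %.

5. The forecast gives L at 37 % for zeta, “only narrowly above D”, and L at 46 % for alpha.

The flasks give L at 41.6 % in zeta, with D at 33.3 %, and L at 48.8 % in alpha.

    D + G ⇌ L (K = 9.50 /M, k = 0.00515 /M/s)
    D + G ⇌ J (K = 2.90 /M, k = 0.00191 /M/s)
    D + Z → E (k = 7.93 × 10⁻⁴ /M/s)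

The gap is E: 9.99 % in zeta against κ's 11.2 %, 15.9 % in alpha against 18.8 %. In alpha at 10.0 min, the step to L, taken by itself with both directions together, relaxes with a half-life of 3.59 min, shorter than the run, while the slowest mode of the whole flask has 29.3 min, longer than the run. Alpha's L stands at 48.8 %, and at 100 min at 37.1 %, with E at 44.8 %.

In the neighbour flask, alpha with 2.5 M of Z and 10 % of D left, κ books 30.8 % to the gap. The computed E there is 32.1 %, with L at 42.7 %.

(The runs are simulated for substances that don't exist.)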